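Against the blue run, the red run holds more starting material and a lower percentage of isomer of the product B, so I turn the percentages into concentrations.

| setting | blue | green | red | flask |
|---|---|---|---|---|
| starting material | 0.30 M | 0.30 M | 0.45 M | 0.30 M |
| protic impurity | 3 mM | 12 mM | 6 mM | 6.00 mM |
| remark | run made earlier | run made earlier | run made earlier |  |
| time |  |  |  | 8.0 d |

- blue (time / d: starting material / %, target / %, isomer of the product B / %): 1.67: 2.1, 73.8, 19.4; 3.00: 2.1, 73.9, 20.3; 5.00: 2.2, 74.1, 20.2; 6.00: 2.5, 74.5, 19.6; 8.00: 2.2, 74.1, 20.0
- green (time / d: starting material / %, target / %, isomer of the product B / %): 0.625: 1.6, 71.8, 19.4; 2.08: 2.3, 71.2, 20.1; 4.00: 2.2, 71.1, 19.9; 6.00: 1.9, 71.9, 20.7; 8.00: 1.7, 70.8, 19.4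
- red (time / d: starting material / %, target / %, isomer of the product B / %): 1.67: 1.6, 81.9, 13.1; 3.00: 1.3, 82.4, 13.0; 5.00: 1.2, 81.8, 13.8; 6.00: 1.6, 81.7, 13.2; 8.00: 1.2, 81.8, 13.3

(readings scatter by 0.3 percentage points)

- what was read earlier has a scatter of 0.3 percentage points, one standard deviation
- a reading or a percentage of target counts all its forms, free or not
- the reaction counts as stopped when no species that holds the starting material changes by six tenths of a point or more over the second half of the time

1. which holds at 8.0 d: what has brought the reaction to rest, or that it has not come to rest (all of the starting material has reacted / it is still moving / forward and back rates have come level)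
2. conversion of starting material at 8.0 d
3. amount of target at 8.0 d, in percent of the starting material charged
4. amount of isomer of the product B at 8.0 d, in percent of the starting material charged

The readings of each run lie flat from the first one, so I take run means. I treat the protic impurity as the limiting reagent of a one-for-one loss of starting material. W is then the charge minus target minus [protic impurity]:

| run | W | [isomer of the product B] | [starting material] |
|---|---|---|---|
| blue | 74.8 mM | 59.7 mM | 6.66 mM |
| green | 73.9 mM | 59.7 mM | 5.82 mM |
| red | 75.4 mM | 59.8 mM | 6.21 mM |

W spans 1.44 mM across these runs and averages 74.7 mM. My number is the lost share, (W + [protic impurity]) over the [starting material] charged: the part of the charge that does not end as target. For the flask it is 26.9%, so I expect target at 73.1%.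

One number is not enough: it does not divide the loss. The columns do: isomer of the product B at 59.7 mM gives 19.9%. Starting material, flat and not zero at 6.23 mM, gives conversion 97.9%, so I expect forward and back rates level.

The forecast says forward and back rates have come level, conversion 97.9%, target 73.2% and isomer of the product B 20%, reasoning that “The plateaus are flat from the first reading”.

The flask gives forward and back rates have come level, conversion 97.9%, target 73.1% and isomer of the product B 20.1%.

    target ⇌ isomer of the product B (K = 0.727, k = 4.34 × 10⁻⁵ s⁻¹)
    starting material + protic impurity → quenched substrate (k = 0.0141 M⁻¹ s⁻¹)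
    crystals ⇌ target, rate k3*(cs3 - [target]) while solid is left; crystals form when [target] > cs3 (solubility = 0.0830 M, k = 0.00190 s⁻¹)
    starting material ⇌ target (K = 13.3, k = 2.13 × 10⁻⁴ s⁻¹)
    target ⇌ isomer of the product A (K = 0.0990, k = 5.93 × 10⁻⁵ s⁻¹)

The relaxation half-life of dissolved target and isomer of the product B by the step between them alone, both ways together, is 0.0778 d, short against 8.0 d. In this flask target, crystals included, stands at 73.4% at 0.800 d and 73.1% at 80.0 d, so waiting adds no target.

For the neighbour with 0.0015 M of protic impurity, the lost share becomes 25.4%, which gives target at 74.6%. That neighbour computes to 74.6%, with isomer of the product B at 20.1%.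

The runs were computed from invented constants.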